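**Plan**

1. Numbering: carbons C1–C22 in the order of the target SMILES (C1–C3 isopropenyl, C4, C5, C6, C7(=O), C8, C9, C10(=O), C11, C12, C13(–C14)=C15, C16, C17–C22 arene). Ring A = arene; ring B = C6–C16–C17–C22–C11; ring C = cyclohexene C6/C11/C12/C13/C15/C16; ring D = 1,4-dione C6–C11; ring E = cyclopentanone C4–C8.
2. Retrosynthesis: cut C11–C22 (ring B, closed last), then C4–C8 (ring E, allylsilane onto an enedione), then C6–C16 and C11–C12 (ring C, Diels–Alder). This leaves aryl diene 8 and the epoxide-masked 2-allylquinone 4.
3. Forward: ring D (from a p-methoxyphenol) → ring C → unmasking of the C8=C9 enedione → ring E → ring B → release of the ring A hydroquinone.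
4. Stereochemistry: a tartrate-controlled epoxide at C8/C9 (removed later) steers the diene to one face and the endo rule fixes C6 and C16. C8 follows from the tether, C4 from an open transition state, C11 from the geometry of the last ring closure.
5. Feature that enables the key event: the C7 ketone cannot enolise (C6 quaternary, C8 bridgehead), so C11 is the one α-carbon of the diketone that the C22–Br bond, held on C16 across ring C, can reach.

Key step: step 10

Assumption: diisopropyl D-tartrate is taken to give the (1S,6R)-epoxide 3; if the sense of induction is the opposite, the L-tartrate is used.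

Step 1
Reactants: 1 2-allyl-4-methoxyphenol
Product: 2 2-allyl-4,4-dimethoxycyclohexa-2,5-dien-1-one
Conditions: PhI(OAc)2, MeOH, 0 °C
Reagents that add atoms: methanol, CO
Why: hypervalent-iodine oxidative dearomatisation of a p-methoxyphenol in methanol gives the quinone monoketal with the free carbonyl (C7) next to the allyl-bearing carbon, and the isolated alkene is not touched.

Step 2
Reactants: 2 2-allyl-4,4-dimethoxycyclohexa-2,5-dien-1-one
Product: 3 (1S,6R)-3-allyl-5,5-dimethoxy-7-oxabicyclo[4.1.0]hept-3-en-2-one
Conditions: Ph3COOH, NaN(SiMe3)2, diisopropyl D-tartrate, PhMe, −60 °C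
Reagents that add atoms: trityl hydroperoxide, OOC(c1ccccc1)(c1ccccc1)c1ccccc1
Why: tartrate-mediated asymmetric nucleophilic (Weitz–Scheffer-type) epoxidation of a quinone monoketal, in which the peroxide adds to the α-unsubstituted enone C8=C9 in preference to the allyl-substituted one and the sodium tartrate complex selects the enone face, which sets C8 and C9.

Step 3
Reactants: 3 (1S,6R)-3-allyl-5,5-dimethoxy-7-oxabicyclo[4.1.0]hept-3-en-2-one
Product: 4 (1S,6R)-3-allyl-7-oxabicyclo[4.1.0]hept-3-ene-2,5-dione
Conditions: aq. CF3CO2H, CH2Cl2, 0 °C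
Reagents that add atoms: water, O
Why: acid-catalysed ketal hydrolysis frees the C10 carbonyl, while the epoxide, flanked by two electron-poor carbons, should resist acid opening.

Step 4
Reactants: 5 2-bromo-1,4-dimethoxybenzene
Product: 6 2-bromo-3,6-dimethoxybenzaldehyde
Conditions: LiN(i-Pr)2, THF, −78 °C; then DMF
Reagents that add atoms: N,N-dimethylformamide, CN(C)C=O
Why: directed ortho-lithiation at the most acidic position, between bromine and methoxy (kept at −78 °C so that no aryne forms), followed by formylation.

Step 5
Reactants: 6 2-bromo-3,6-dimethoxybenzaldehyde; 7 diethyl (2-methylallyl)phosphonate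
Product: 8 2-bromo-1,4-dimethoxy-3-[(1E)-3-methylbuta-1,3-dien-1-yl]benzene
Conditions: n-BuLi, THF, −78 → 25 °C
Reagents that add atoms: none
Why: Horner–Wadsworth–Emmons olefination through the α-carbanion of the allylic phosphonate gives the (E)-1-aryl-1,3-diene.

Step 6
Reactants: 4 (1S,6R)-3-allyl-7-oxabicyclo[4.1.0]hept-3-ene-2,5-dione; 8 2-bromo-1,4-dimethoxy-3-[(1E)-3-methylbuta-1,3-dien-1-yl]benzene
Product: 9 epoxide-bearing Diels–Alder adduct (6S,8S,9R,11R,16S)
Conditions: PhMe, BHT (cat.), 70 °C
Reagents that add atoms: none
Why: thermal normal-demand Diels–Alder reaction on the only dienophilic bond of 4 (C6=C11), in which the more nucleophilic diene terminus C12 bonds to the unsubstituted C11 and the aryl-bearing C16 to C6, the diene comes in anti to the epoxide oxygen and endo to the dione, and C6, C11 and C16 are set with the aryl group cis to C7.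

Step 7
Reactants: 9 epoxide-bearing Diels–Alder adduct (6S,8S,9R,11R,16S)
Product: 11 (4aS,5S,8aR)-4a-allyl-5-(2-bromo-3,6-dimethoxyphenyl)-7-methyl-4a,5,8,8a-tetrahydronaphthalene-1,4-dione, via hydroxy diketone 10 (not isolated)
Conditions: SmI2, THF–MeOH, −78 °C; then MsCl, Et3N, CH2Cl2, 0 °C
Reagents that add atoms: none
Why: SmI2 opens the α,β-epoxy ketone reductively at the C–O bond α to the carbonyl (the aryl bromide is inert without additives) and mesylation of aldol 10 triggers E1cB elimination, which regenerates the C8=C9 enedione and erases the C8 and C9 stereocentres once they have served.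

Step 8
Reactants: 11 (4aS,5S,8aR)-4a-allyl-5-(2-bromo-3,6-dimethoxyphenyl)-7-methyl-4a,5,8,8a-tetrahydronaphthalene-1,4-dione; 12 trimethyl(2-methylallyl)silane
Product: 13 (4aS,5S,8aR)-5-(2-bromo-3,6-dimethoxyphenyl)-7-methyl-4a-[(E)-3-methyl-4-(trimethylsilyl)but-2-enyl]-4a,5,8,8a-tetrahydronaphthalene-1,4-dione
Conditions: RuCl2(H2IMes)(=CH–C6H4-2-O-i-Pr) (second-generation Hoveyda–Grubbs catalyst, 10 mol %), excess 12, CH2Cl2, 40 °C
Reagents that add atoms: none
Why: olefin cross-metathesis of the terminal allyl group with an excess of the 1,1-disubstituted allylsilane, in which the trisubstituted C13=C15 and the electron-poor C8=C9 bonds should not take part, and either alkene geometry of 13 serves in step 9.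

Step 9
Reactants: 13 (4aS,5S,8aR)-5-(2-bromo-3,6-dimethoxyphenyl)-7-methyl-4a-[(E)-3-methyl-4-(trimethylsilyl)but-2-enyl]-4a,5,8,8a-tetrahydronaphthalene-1,4-dione
Product: 14 tricyclic bromo diketone (4S,6S,8R,11R,16S)
Conditions: TiCl4, CH2Cl2, −78 °C; aq. NaHCO3 work-up
Reagents that add atoms: none
Why: intramolecular Hosomi–Sakurai conjugate allylation, in which TiCl4 should bind the less hindered C10 carbonyl, the γ-carbon C4 of the allylsilane adds 5-exo to C8 on the face that carries C5 (which fixes C8), loss of silicon leaves the isopropenyl group, and an open antiperiplanar transition state that keeps the bulky C2 end away from the concave enedione should place the isopropenyl group exo at C4.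

Step 10
Reactants: 14 tricyclic bromo diketone (4S,6S,8R,11R,16S)
Product: 15 dimethyl ether of the target (4S,6S,8R,11R,16R)
Conditions: Pd2(dba)3 (5 mol %), (t-Bu)3P·HBF4 (12 mol %), NaOt-Bu, PhMe, 80 °C
Reagents that add atoms: none
Why: Oxidative addition of zerovalent palladium into the C22–Br bond, deprotonation of the C10 ketone by NaOt-Bu and C-palladation at C11 give a six-membered C,C-palladacycle, and its reductive elimination forms the C11–C22 bond. The closest known reaction type is the intramolecular Buchwald–Hartwig α-arylation of ketones, which is established for benzo-fused bridged ketones with α-quaternary carbons. Ring B closes as a five-membered ring in the 5-(enolexo) mode, the enolate bond C10=C11 lying outside the new ring. The new quaternary stereocentre C11 is controlled by the C16 stereocentre, because the aryl group can reach only the enolate face cis to the C16–C17 bond across ring C, so the C11 configuration of 14 does not matter. The step needs site selectivity among the α-carbons, and the substrate secures it: the C7 ketone cannot enolise (C6 quaternary, C8 bridgehead) and, of the two α-carbons of C10, only C11 is within reach, while enolisation toward C9 is reversible and unproductive. A bulky electron-rich phosphine is chosen to favour reductive elimination at the congested carbon over Heck-type insertion into the nearby C13=C15 bond.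

Step 11
Reactants: 15 dimethyl ether of the target (4S,6S,8R,11R,16R)
Product: 17 target hydroquinone CNP0287617.1, via cyclised quinone 16 (not isolated)
Conditions: (NH4)2Ce(NO3)6, MeCN–H2O, 0 °C; then aq. Na2S2O4
Reagents that add atoms: water, O
Why: oxidative demethylation of the p-dimethoxyarene to the quinone (alkenes and ketones are inert, and C16–H is now a bridgehead, so no quinone methide can form) followed by dithionite reduction in the same flask gives the hydroquinone without touching any stereocentre.

**Compound list**

1 | 2-allyl-4-methoxyphenol | C=CCc1cc(OC)ccc1O | starting material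
2 | 2-allyl-4,4-dimethoxycyclohexa-2,5-dien-1-one | C=CCC1=CC(OC)(OC)C=CC1=O | intermediate
3 | (1S,6R)-3-allyl-5,5-dimethoxy-7-oxabicyclo[4.1.0]hept-3-en-2-one (epoxide at C8–C9) | C=CCC1=CC(OC)(OC)[C@@H]2O[C@@H]2C1=O | intermediate
4 | (1S,6R)-3-allyl-7-oxabicyclo[4.1.0]hept-3-ene-2,5-dione | C=CCC1=CC(=O)[C@@H]2O[C@@H]2C1=O | intermediate
5 | 2-bromo-1,4-dimethoxybenzene | COc1ccc(OC)c(Br)c1 | starting material
6 | 2-bromo-3,6-dimethoxybenzaldehyde | O=Cc1c(OC)ccc(OC)c1Br | intermediate
7 | diethyl (2-methylallyl)phosphonate | CCOP(=O)(CC(C)=C)OCC | starting material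
8 | 2-bromo-1,4-dimethoxy-3-[(1E)-3-methylbuta-1,3-dien-1-yl]benzene | C=C(C)/C=C/c1c(OC)ccc(OC)c1Br | intermediate
9 | epoxide-bearing Diels–Alder adduct: rings C and D cis-fused, allyl on C6, 2-bromo-3,6-dimethoxyphenyl on C16 cis to C7, epoxide at C8–C9 on the face away from ring C; (6S,8S,9R,11R,16S) in the plan numbering | C=CC[C@@]23C(=O)[C@H]4O[C@H]4C(=O)[C@@H]2CC(C)=C[C@@H]3c1c(OC)ccc(OC)c1Br | intermediate
10 | hydroxy diketone: 9 with the epoxide opened to C8–OH (8S) and C9H2 (the C9-hydroxy regioisomer would converge) | C=CC[C@@]23C(=O)[C@@H](O)CC(=O)[C@@H]2CC(C)=C[C@@H]3c1c(OC)ccc(OC)c1Br | intermediate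
11 | (4aS,5S,8aR)-4a-allyl-5-(2-bromo-3,6-dimethoxyphenyl)-7-methyl-4a,5,8,8a-tetrahydronaphthalene-1,4-dione | C=CC[C@@]23C(=O)C=CC(=O)[C@@H]2CC(C)=C[C@@H]3c1c(OC)ccc(OC)c1Br | intermediate
12 | trimethyl(2-methylallyl)silane | C=C(C)C[Si](C)(C)C | starting material
13 | (4aS,5S,8aR)-5-(2-bromo-3,6-dimethoxyphenyl)-7-methyl-4a-[(E)-3-methyl-4-(trimethylsilyl)but-2-enyl]-4a,5,8,8a-tetrahydronaphthalene-1,4-dione | C[Si](C)(C)C/C(C)=C/C[C@@]23C(=O)C=CC(=O)[C@@H]2CC(C)=C[C@@H]3c1c(OC)ccc(OC)c1Br | intermediate
14 | tricyclic bromo diketone (rings C, D, E closed): isopropenyl exo on C4, C11–H trans to the aryl group on ring C, 2-bromo-3,6-dimethoxyphenyl on C16 cis to C7; (4S,6S,8R,11R,16S) in the plan numbering | C=C(C)[C@H]1C[C@@]23C(=O)[C@@H]1CC(=O)[C@@H]2CC(C)=C[C@@H]3c1c(OC)ccc(OC)c1Br | intermediate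
15 | dimethyl ether of the target (rings A–E complete); (4S,6S,8R,11R,16R) in the plan numbering | C=C(C)[C@H]1C[C@@]23C(=O)[C@@H]1CC(=O)[C@@]21CC(C)=C[C@@H]3c2c(OC)ccc(OC)c21 | intermediate
16 | cyclised quinone (target with ring A as p-benzoquinone) | C=C(C)[C@H]1C[C@@]23C(=O)[C@@H]1CC(=O)[C@@]21CC(C)=C[C@@H]3C2=C1C(=O)C=CC2=O | intermediate
17 | target hydroquinone CNP0287617.1; (4S,6S,8R,11R,16R) in the plan numbering, C7 syn to the arene bridge, isopropenyl exo | C=C(C)[C@H]1C[C@@]23C(=O)[C@@H]1CC(=O)[C@@]21CC(C)=C[C@@H]3c2c(O)ccc(O)c21 | target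

**Totals**

Total steps: 11. Longest linear sequence: 9 steps (steps 1, 2, 3, 6, 7, 8, 9, 10, 11).

**Steps most likely to fail**

Step 9. What may go wrong: the allylsilane adds to the C10 carbonyl carbon or to C9 instead of C8, or the isopropenyl group is placed endo at C4. Fallback: ring E is closed from the other side, with C8 as the nucleophile. Setting out from 11, cross-metathesis with 2-methylallyl acetate (same ruthenium catalyst) should give the allylic acetate F1. Conjugate reduction with KBH(s-Bu)3 (THF, −78 °C; hydride to the less hindered C9) generates the C7–C8 enolate regiospecifically. Pd(PPh3)4 then ionises the acetate so that C8 attacks the internal allyl terminus C4 (intramolecular Tsuji–Trost allylation, five- in preference to seven-membered ring). This comes back to the route at 14.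

Step 10. What may go wrong: oxidative addition into the doubly ortho-substituted C–Br bond is slow and protodebromination takes over, or reductive elimination fails at the congested carbon. Fallback: the electrophile is changed from an arylpalladium species to a haloquinone. Setting out from 14, (NH4)2Ce(NO3)6 in aqueous MeCN should give the bromoquinone F2. With Cs2CO3 in DMF the C10 enolate adds through C11 to the bromine-bearing quinone carbon C22 and bromide is expelled (addition–elimination on a 2-haloquinone). This comes back to the route at quinone 16, which Na2S2O4 reduces to 17 as in step 11.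

Step 7. What may go wrong: over-reduction of the 1,4-diketone by SmI2, or retro-aldol fragmentation of intermediate 10 before the elimination. Fallback: the C8=C9 bond is masked as a cyclopentadiene adduct instead of an epoxide, so that unmasking needs heat only. Setting out from 1, (NH4)2Ce(NO3)6 oxidation gives 2-allyl-1,4-benzoquinone F3. An enantioselective Diels–Alder reaction with cyclopentadiene at the unsubstituted C8=C9 bond gives the endo cyclopentadiene adduct F4 (triflimide salt of the diphenylprolinol-derived B-(o-tolyl)oxazaborolidine, CH2Cl2, −78 °C; catalyst enantiomer chosen to give the adduct as drawn). Thermal Diels–Alder reaction of F4 with 8 on its convex face gives the double adduct F5. Thermolysis (Ph2O, 220 °C, N2 stream) expels cyclopentadiene and comes back to the route at 11.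

**Further compounds**

F1 | step 9 | (4aS,5S,8aR)-4a-[(E)-4-acetoxy-3-methylbut-2-enyl]-5-(2-bromo-3,6-dimethoxyphenyl)-7-methyl-4a,5,8,8a-tetrahydronaphthalene-1,4-dione | CC(=O)OC/C(C)=C/C[C@@]23C(=O)C=CC(=O)[C@@H]2CC(C)=C[C@@H]3c1c(OC)ccc(OC)c1Br
F2 | step 10 | bromoquinone: 14 with the aryl group oxidised to 3-bromo-1,4-benzoquinon-2-yl | C=C(C)[C@H]1C[C@@]23C(=O)[C@@H]1CC(=O)[C@@H]2CC(C)=C[C@@H]3C1=C(Br)C(=O)C=CC1=O
F3 | step 7 | 2-allylcyclohexa-2,5-diene-1,4-dione | C=CCC1=CC(=O)C=CC1=O
F4 | step 7 | endo Diels–Alder adduct of F3 with cyclopentadiene at C8=C9 (2-allyl-4a,5,8,8a-tetrahydro-5,8-methanonaphthalene-1,4-dione, absolute configuration as in the SMILES) | C=CCC1=CC(=O)[C@@H]2[C@@H]3C=C[C@@H](C3)[C@@H]2C1=O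
F5 | step 7 | double adduct: 11 with C8 and C9 bridged endo by cyclopent-2-ene-1,3-diyl on the face away from ring C | C=CC[C@@]23C(=O)[C@H]4[C@H]5C=C[C@H](C5)[C@H]4C(=O)[C@@H]2CC(C)=C[C@@H]3c1c(OC)ccc(OC)c1Br
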